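**Retrosynthetic overview**

1. Ring A (the 4-bromo-3,3-dimethylcyclohexan-1-ol) is closed last, at the bond between its gem-dimethyl carbon and the ring CH2 that separates that carbon from the carbinol carbon. A bromonium ion on a prenyl terminus is opened at its tertiary carbon by the CH2 end of a 1,1-disubstituted alkene, and the cation developing at the future carbinol carbon is quenched by a 1,2-shift of the CH2 arm that carries the tricycle from a neighbouring silyloxy carbon. That carbon is later excised as acetate (Baeyer–Villiger), which uncovers the ring A hydroxyl.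
2. Enabling feature: the gem-dimethyl carbon of ring A is quaternary and lies next to the secondary CHBr carbon (the imprint of a Markovnikov-opened bromonium ion). It is also 1,3 to the carbinol carbon, which is fully substituted and carries oxygen and an exocyclic CH2 (the imprint of a 2-substituted allylic carbinol). The cis-1,4 relation of Br and OH is what a chair transition state with anti migration gives.
3. The cyclisation precursor comes from the 2-lithio-1,5-diene of 6-methylhept-5-en-2-one (Shapiro reaction) and the methyl ketone of the bromo tricyclic lactone.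
4. Tricycle: rings B (cyclopentane) and C (cyclohexene) are formed together by an intramolecular Diels–Alder reaction of a (Z)-β-bromoacrylate with an (E)-diene, which sets the quaternary carbon, the trans ring fusion and the C–Br centre from one rhodium-set stereocentre. Ring D (γ-lactone) follows by acid lactonisation onto the ring C alkene.
5. Order of ring formation: B and C together, then D, then A.

Key step: step 10

**Remarks and assumptions**

- Naming: "Lac" is the tricyclic unit of the target bonded through C-1. It is a trans-fused octahydroindene (indene numbering) with 4-bromo and 7-methyl groups, whose C-3a carboxyl is lactonised onto the oxygen at C-7; configuration 1S,3aS,4S,7R,7aS.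
- Assumption: but-1-en-3-yne is taken as commercially supplied in solution.
- Assumption: the facial sense of the two catalyst-controlled steps (4 and 10) follows the standard models for these catalyst classes; if a catalyst delivers the opposite face, its antipode is used with no other change.

**Route**

Step 1
Reactants: 1 methyl propiolate; 2 acrolein
Product: 3 methyl (2Z)-2-(bromomethylidene)-5-oxopentanoate
Conditions: Pd(OAc)2 (5 mol %), LiBr (4 equiv), acrolein (3 equiv), AcOH, 25 °C
Reagents that add atoms: lithium bromide, [Li+].[Br-]
Why: Halopalladation–conjugate addition–protonolysis: bromide adds anti to divalent palladium across the ynoate (Br at the β-carbon, Pd at the α-carbon), the α-vinylpalladium adds to acrolein and the palladium enolate is protonated by AcOH, so bromine ends cis to the ester (Z) and the three-carbon aldehyde arm sits on the α-carbon.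

Step 2
Reactants: 3 methyl (2Z)-2-(bromomethylidene)-5-oxopentanoate; 4 1-(triphenylphosphoranylidene)propan-2-one
Product: 5 methyl (2Z,5E)-2-(bromomethylidene)-7-oxooct-5-enoate
Conditions: CH2Cl2, 25 °C
Reagents that add atoms: none
Why: Wittig olefination with a stabilised ylide should give the (E)-enone and leave the hindered, less electrophilic bromoacrylate untouched.

Step 3
Reactants: 6 but-1-en-3-yne
Product: 8 (E)-4,4,5,5-tetramethyl-2-(2-methylbuta-1,3-dien-1-yl)-1,3,2-dioxaborolane, via dienylalane 7 (not isolated)
Conditions: AlMe3 (1.2 equiv), Cp2ZrCl2 (20 mol %), CH2Cl2, 0 → 25 °C; then 2-isopropoxy-4,4,5,5-tetramethyl-1,3,2-dioxaborolane, THF, 0 °C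
Reagents that add atoms: trimethylaluminium, C[Al](C)C; 2-isopropoxy-4,4,5,5-tetramethyl-1,3,2-dioxaborolane, CC(C)OB1OC(C)(C)C(C)(C)O1
Why: Zirconium-catalysed Negishi carboalumination adds CH3 and Al syn across the alkyne with Al on the terminal carbon, and exchange with the isopropoxyborolane gives the (E)-dienylboronate with retention.

Step 4
Reactants: 5 methyl (2Z,5E)-2-(bromomethylidene)-7-oxooct-5-enoate; 8 (E)-4,4,5,5-tetramethyl-2-(2-methylbuta-1,3-dien-1-yl)-1,3,2-dioxaborolane
Product: 9 methyl (2Z,5S,6E)-2-(bromomethylidene)-7-methyl-5-(2-oxopropyl)nona-6,8-dienoate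
Conditions: [Rh(cod)Cl]2 (2.5 mol %), (R)-BINAP (6 mol %), KOH (0.3 equiv), 8 (1.5 equiv), dioxane/H2O 10:1, 40 °C
Reagents that add atoms: none
Why: Rhodium-catalysed asymmetric conjugate addition (Hayashi–Miyaura reaction) transfers the dienyl group to the β-carbon of the disubstituted enone, which is far more reactive than the trisubstituted bromoacrylate, and the BINAP ligand sets the single stereocentre (5S), (R)-BINAP being expected to direct attack to the α-re face.

Step 5
Reactants: 9 methyl (2Z,5S,6E)-2-(bromomethylidene)-7-methyl-5-(2-oxopropyl)nona-6,8-dienoate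
Product: 10 methyl (1S,3aS,4S,7aR)-4-bromo-7-methyl-1-(2-oxopropyl)-1,2,3,4,5,7a-hexahydro-3aH-indene-3a-carboxylate (trans ring fusion, Br cis to the ester, side chain cis to H-7a)
Conditions: EtAlCl2 (2.5 equiv), CH2Cl2, −78 → −20 °C
Reagents that add atoms: none
Why: Type 1 intramolecular Diels–Alder reaction: the (Z)-dienophile places Br cis to the ester, the Lewis acid-complexed ester sits endo, which with a three-atom tether means a trans ring fusion, and A(1,3) strain between the diene methyl group and the allylic stereocentre puts its hydrogen in the diene plane so that the dienophile adds anti to the oxopropyl arm, which fixes the quaternary carbon, C-4 and C-7a relative to C-1.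

Step 6
Reactants: 10 methyl (1S,3aS,4S,7aR)-4-bromo-7-methyl-1-(2-oxopropyl)-1,2,3,4,5,7a-hexahydro-3aH-indene-3a-carboxylate
Product: 11 1-(Lac)propan-2-one (bromo keto lactone)
Conditions: TfOH (1.5 equiv), CH2Cl2, −20 → 0 °C; aq. NaHCO3
Reagents that add atoms: none
Why: Acid-mediated lactonisation of a γ,δ-unsaturated ester: Markovnikov protonation of the ring C alkene gives the tertiary C-7 cation, which only the ester carbonyl on the same face can reach (the methyl group leaves as MeOTf, hydrolysed on work-up), so the new C-7 centre (oxygen cis to the carboxyl carbon, methyl equatorial) is dictated by the bridged bicycle.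

Step 7
Reactants: 12 6-methylhept-5-en-2-one; 13 2,4,6-triisopropylbenzenesulfonyl hydrazide
Product: 14 N'-(6-methylhept-5-en-2-ylidene)-2,4,6-triisopropylbenzenesulfonohydrazide
Conditions: MeOH, HCl (cat.), 25 °C
Reagents that add atoms: none
Why: Condensation of the ketone with the sulfonyl hydrazide gives the hydrazone needed for the Shapiro reaction.

Step 8
Reactants: 14 N'-(6-methylhept-5-en-2-ylidene)-2,4,6-triisopropylbenzenesulfonohydrazide; 11 1-(Lac)propan-2-one
Product: 17 1-(Lac)-2,7-dimethyl-3-methylideneoct-6-en-2-ol (both carbinol epimers), via vinyllithium 15 (not isolated), via vinylcerium dichloride 16 (not isolated)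
Conditions: 14 (2.5 equiv), n-BuLi (5.0 equiv), THF, −78 → 0 °C; CeCl3 (2.6 equiv), −78 °C; then 11, −78 °C; aq. NH4Cl
Reagents that add atoms: none
Why: The Shapiro reaction (deprotonation on the methyl side, loss of sulfinate and dinitrogen) gives the 2-lithio-1,5-diene, and its organocerium derivative should add to the methyl ketone without enolisation and without touching the hindered lactone or the secondary bromide at −78 °C; the new carbinol centre forms unselectively and is destroyed in step 10.

Step 9
Reactants: 17 1-(Lac)-2,7-dimethyl-3-methylideneoct-6-en-2-ol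
Product: 18 [1-(Lac)-2,7-dimethyl-3-methylideneoct-6-en-2-yl]oxy(trimethyl)silane (both carbinol epimers)
Conditions: N-(trimethylsilyl)imidazole (3 equiv), CH2Cl2, 25 °C
Reagents that add atoms: N-(trimethylsilyl)imidazole, C[Si](C)(C)n1ccnc1
Why: Silylation of the tertiary alcohol, so that the 1,2-shift of step 10 ends in a silyloxocarbenium ion and oxirane formation by a free hydroxyl is excluded.

Step 10
Reactants: 18 [1-(Lac)-2,7-dimethyl-3-methylideneoct-6-en-2-yl]oxy(trimethyl)silane
Product: 21 1-[(1S,4S)-4-bromo-3,3-dimethyl-1-(Lac-methyl)cyclohexyl]ethan-1-one, via bromonium ion 19 (not isolated), via silyloxocarbenium ion 20 (not isolated)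
Conditions: chiral BINOL-derived thiophosphoramide Lewis base (10 mol %), 1,3-dibromo-5,5-dimethylhydantoin (0.6 equiv), toluene/CH2Cl2 1:1, −78 → −40 °C; aq. Na2S2O3
Reagents that add atoms: 1,3-dibromo-5,5-dimethylhydantoin, CC1(C)N(Br)C(=O)N(Br)C1=O
Why: Proposed new method: the Lewis base–Br+ complex brominates the more electron-rich trisubstituted alkene to bromonium ion 19, whose tertiary carbon is attacked in a chair transition state by the CH2 terminus of the 1,1-disubstituted alkene, while the cation developing at the fully substituted alkene carbon is quenched by an antiperiplanar 1,2-shift of the Lac-bearing CH2 group from the adjacent silyloxy carbon, giving oxocarbenium ion 20, which loses the silyl group to the hydantoin anion. The closest known reactions are bromonium-initiated cation–olefin cyclisations and the Prins–pinacol and halonium-induced semipinacol rearrangements of allylic silyl ethers, which have not been combined in this way. Ring A closes in the 6-endo mode with respect to both the bromonium ion (attack at its distal, tertiary carbon) and the 1,1-disubstituted alkene (6-endo-trig). The CHBr centre is set by the chiral Lewis base (the tricycle is too remote to bias the prenyl terminus), and the quaternary centre follows from it: in the chair with bromine equatorial the migrating CH2 enters anti to the new ring bond and so becomes equatorial, which leaves the acetyl group axial and cis to bromine. The step needs site selectivity for the prenyl alkene over the allylic silyl ether alkene, secured by its higher substitution and by the inductive deactivation of the latter by the allylic oxygen, and preference for CH2 over CH3 migration, secured by the higher migratory aptitude of the primary alkyl group; both carbinol epimers of 18 converge because that centre becomes the ketone carbon.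

Step 11
Reactants: 21 1-[(1S,4S)-4-bromo-3,3-dimethyl-1-(Lac-methyl)cyclohexyl]ethan-1-one
Product: 22 (1S,4S)-4-bromo-3,3-dimethyl-1-(Lac-methyl)cyclohexyl acetate
Conditions: m-CPBA (3 equiv), NaHCO3, CH2Cl2, 0 → 25 °C
Reagents that add atoms: 3-chloroperoxybenzoic acid, OOC(=O)c1cccc(Cl)c1
Why: Baeyer–Villiger oxidation: the tertiary ring carbon migrates in preference to methyl and with retention, which turns the axial acetyl group into the axial acetate.

Step 12
Reactants: 22 (1S,4S)-4-bromo-3,3-dimethyl-1-(Lac-methyl)cyclohexyl acetate
Product: 23 (1S,4S)-4-bromo-3,3-dimethyl-1-(Lac-methyl)cyclohexan-1-ol (target)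
Conditions: K2CO3 (2 equiv), MeOH, 40 °C; aq. NH4Cl
Reagents that add atoms: none
Why: Methanolysis (transesterification) of the tertiary acetate; the γ-lactone, if opened, should reclose at equilibrium, and the equatorial neopentyl-type bromides have no antiperiplanar hydrogen for elimination.

**Compound list**

1 | methyl propiolate | C#CC(=O)OC | starting material
2 | acrolein | C=CC=O | starting material
3 | methyl (2Z)-2-(bromomethylidene)-5-oxopentanoate | O=CCC/C(=C/Br)C(=O)OC | intermediate
4 | 1-(triphenylphosphoranylidene)propan-2-one | CC(=O)C=P(c1ccccc1)(c1ccccc1)c1ccccc1 | starting material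
5 | methyl (2Z,5E)-2-(bromomethylidene)-7-oxooct-5-enoate | CC(=O)/C=C/CC/C(=C/Br)C(=O)OC | intermediate
6 | but-1-en-3-yne | C=CC#C | starting material
7 | (E)-dimethyl(2-methylbuta-1,3-dien-1-yl)alane (not isolated) | C=C/C(C)=C/[Al](C)C | intermediate
8 | (E)-4,4,5,5-tetramethyl-2-(2-methylbuta-1,3-dien-1-yl)-1,3,2-dioxaborolane | C=C/C(C)=C/B1OC(C)(C)C(C)(C)O1 | intermediate
9 | methyl (2Z,5S,6E)-2-(bromomethylidene)-7-methyl-5-(2-oxopropyl)nona-6,8-dienoate | CC(=O)C[C@H](CC/C(=C/Br)C(=O)OC)/C=C(\C)C=C | intermediate
10 | methyl (1S,3aS,4S,7aR)-4-bromo-7-methyl-1-(2-oxopropyl)-1,2,3,4,5,7a-hexahydro-3aH-indene-3a-carboxylate | CC(=O)C[C@@H]1CC[C@]2(C(=O)OC)[C@@H](Br)CC=C(C)[C@@H]12 | intermediate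
11 | 1-(Lac)propan-2-one: (1S,3aS,4S,7R,7aS)-4-bromo-7-methyl-1-(2-oxopropyl)-trans-octahydroindene-3a-carboxylic acid 3a→7 lactone | CC(=O)C[C@@H]1CC[C@]23C(=O)O[C@](C)(CC[C@@H]2Br)[C@@H]13 | intermediate
12 | 6-methylhept-5-en-2-one | CC(=O)CCC=C(C)C | starting material
13 | 2,4,6-triisopropylbenzenesulfonyl hydrazide | CC(C)c1cc(C(C)C)c(S(=O)(=O)NN)c(C(C)C)c1 | starting material
14 | N'-(6-methylhept-5-en-2-ylidene)-2,4,6-triisopropylbenzenesulfonohydrazide | CC(C)=CCCC(C)=NNS(=O)(=O)c1c(C(C)C)cc(C(C)C)cc1C(C)C | intermediate
15 | 2-lithio-6-methylhepta-1,5-diene (not isolated) | [Li]C(=C)CCC=C(C)C | intermediate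
16 | dichloro(6-methylhepta-1,5-dien-2-yl)cerium (not isolated) | Cl[Ce](Cl)C(=C)CCC=C(C)C | intermediate
17 | 1-(Lac)-2,7-dimethyl-3-methylideneoct-6-en-2-ol, both epimers at the carbinol carbon | CC(C)=CCCC(=C)C(C)(O)C[C@@H]1CC[C@]23C(=O)O[C@](C)(CC[C@@H]2Br)[C@@H]13 | intermediate
18 | trimethylsilyl ether of 17, both epimers at the silyloxy carbon | CC(C)=CCCC(=C)C(C)(O[Si](C)(C)C)C[C@@H]1CC[C@]23C(=O)O[C@](C)(CC[C@@H]2Br)[C@@H]13 | intermediate
19 | bromonium ion of the prenyl terminus of 18, (S) at the future CHBr carbon (not isolated) | CC1(C)[Br+][C@H]1CCC(=C)C(C)(O[Si](C)(C)C)C[C@@H]1CC[C@]23C(=O)O[C@](C)(CC[C@@H]2Br)[C@@H]13 | intermediate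
20 | O-trimethylsilyl oxocarbenium ion of ketone 21 (not isolated) | CC1(C)C[C@@](C(C)=[O+][Si](C)(C)C)(C[C@@H]2CC[C@]34C(=O)O[C@](C)(CC[C@@H]3Br)[C@@H]24)CC[C@@H]1Br | intermediate
21 | 1-[(1S,4S)-4-bromo-3,3-dimethyl-1-(Lac-methyl)cyclohexyl]ethan-1-one (acetyl axial, cis to Br) | CC1(C)C[C@@](C(C)=O)(C[C@@H]2CC[C@]34C(=O)O[C@](C)(CC[C@@H]3Br)[C@@H]24)CC[C@@H]1Br | intermediate
22 | (1S,4S)-4-bromo-3,3-dimethyl-1-(Lac-methyl)cyclohexyl acetate | CC1(C)C[C@@](OC(C)=O)(C[C@@H]2CC[C@]34C(=O)O[C@](C)(CC[C@@H]3Br)[C@@H]24)CC[C@@H]1Br | intermediate
23 | (1S,4S)-4-bromo-3,3-dimethyl-1-(Lac-methyl)cyclohexan-1-ol, CNP0282702.2 | CC1(C)C[C@@](O)(C[C@@H]2CC[C@]34C(=O)O[C@](C)(CC[C@@H]3Br)[C@@H]24)CC[C@@H]1Br | target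

**Step count and risks**

Total steps: 12. Longest linear sequence: 10 (steps 1, 2, 4, 5, 6, 8, 9, 10, 11, 12).

Steps most likely to fail:

1. Step 10 (proposed new method). Processes that may go wrong: migration of the methyl instead of the CH2 group, proton loss from the tertiary cation before the shift, direct bromination of the allylic silyl ether alkene, and weak catalyst control over the face of bromonium formation. The fallback uses known chemistry, sets out from 11 and comes back at 23. Baeyer–Villiger oxidation of 11 (CF3CO3H, Na2HPO4, CH2Cl2; primary alkyl migrates in preference to methyl) should give the acetoxymethyl lactone F1, methanolysis (K2CO3, MeOH) the hydroxymethyl lactone F2, and iodine/PPh3/imidazole the iodomethyl lactone F3. Separately, the dianion of methyl acetoacetate (NaH, then n-BuLi) is alkylated with prenyl bromide to methyl 7-methyl-3-oxooct-6-enoate F4. Bromonium-initiated cyclisation with Et2SBr·SbCl5Br in MeNO2, terminated by the enol carbon of the β-keto ester (the same ring A bond in a known setting), gives methyl 5-bromo-6,6-dimethyl-2-oxocyclohexane-1-carboxylate F5. Krapcho dealkoxycarbonylation (LiCl, wet DMSO, heat) and resolution by preparative chiral chromatography give (S)-4-bromo-3,3-dimethylcyclohexan-1-one F6. Samarium Barbier coupling of F3 with F6 (SmI2, THF, catalytic NiI2, 0 °C; the primary iodide is reduced much faster than the secondary bromides and the lactone is inert) lets the carbon nucleophile attack the ketone from the equatorial side, away from the axial methyl group, which should give the axial hydroxyl cis to bromine, that is 23.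

2. Step 5. Process that may go wrong: poor endo/exo discrimination in the cycloaddition, giving the cis ring fusion alongside the trans one. The fallback sets out from 10, taken as the mixture with its C-7a epimer, and comes back at 11. RhCl3·3H2O (catalytic) in EtOH at 70 °C should move the ring C double bond into the tetrasubstituted C-7/C-7a position, the thermodynamic position in such hydrindenes, so that both epimers converge on the single alkene F7, in which the ring-fusion centre no longer exists. TfOH in CH2Cl2 then adds the ester oxygen to C-7 and a proton to C-7a from opposite faces (anti addition, the oxygen necessarily from the ester face), which re-creates the trans ring fusion and gives 11. Over-isomerisation towards C-1 must be avoided by stopping at the first tetrasubstituted alkene.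

3. Step 4. Processes that may go wrong: protodeboronation or oligomerisation of the dienylboronate, oxidative addition or addition–elimination at the bromoacrylate, and insufficient enantioselectivity. The fallback sets out from 3 and comes back at 9. Wittig olefination of 3 with (triphenylphosphoranylidene)acetaldehyde gives the enal F8, and 8 is converted with aqueous KHF2 into the potassium dienyltrifluoroborate F9. Iminium catalysis with a chiral imidazolidinone salt ((2R,5R)-5-benzyl-2-tert-butyl-3-methylimidazolidin-4-one hydrochloride or its antipode, HF, DME, −20 °C) adds the dienyl group of F9 to the β-carbon of F8 without any transition metal, giving the aldehyde F10. MeMgBr at −78 °C then gives the carbinol F11, and Dess–Martin oxidation returns the methyl ketone 9.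

Further compounds
F1 | step 10 | acetoxymethyl lactone: the lactone unit of 11 with CH2OAc at C-1 in place of the 2-oxopropyl group | CC(=O)OC[C@@H]1CC[C@]23C(=O)O[C@](C)(CC[C@@H]2Br)[C@@H]13
F2 | step 10 | hydroxymethyl lactone: the lactone unit of 11 with CH2OH at C-1 | OC[C@@H]1CC[C@]23C(=O)O[C@](C)(CC[C@@H]2Br)[C@@H]13
F3 | step 10 | iodomethyl lactone: the lactone unit of 11 with CH2I at C-1 | IC[C@@H]1CC[C@]23C(=O)O[C@](C)(CC[C@@H]2Br)[C@@H]13
F4 | step 10 | methyl 7-methyl-3-oxooct-6-enoate | COC(=O)CC(=O)CCC=C(C)C
F5 | step 10 | methyl 5-bromo-6,6-dimethyl-2-oxocyclohexane-1-carboxylate (racemic) | COC(=O)C1C(=O)CCC(Br)C1(C)C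
F6 | step 10 | (S)-4-bromo-3,3-dimethylcyclohexan-1-one | CC1(C)CC(=O)CC[C@@H]1Br
F7 | step 5 | methyl (1S,3aS,4S)-4-bromo-7-methyl-1-(2-oxopropyl)-1,2,3,4,5,6-hexahydro-3aH-indene-3a-carboxylate | CC(=O)C[C@@H]1CC[C@]2(C(=O)OC)[C@@H](Br)CCC(C)=C12
F8 | step 4 | methyl (2Z,5E)-2-(bromomethylidene)-7-oxohept-5-enoate | O=C/C=C/CC/C(=C/Br)C(=O)OC
F9 | step 4 | potassium (E)-trifluoro(2-methylbuta-1,3-dien-1-yl)borate | C=C/C(C)=C/[B-](F)(F)F.[K+]
F10 | step 4 | methyl (2Z,5S,6E)-2-(bromomethylidene)-7-methyl-5-(2-oxoethyl)nona-6,8-dienoate | O=CC[C@H](CC/C(=C/Br)C(=O)OC)/C=C(\C)C=C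
F11 | step 4 | methyl (2Z,5S,6E)-2-(bromomethylidene)-5-(2-hydroxypropyl)-7-methylnona-6,8-dienoate (both carbinol epimers) | CC(O)C[C@H](CC/C(=C/Br)C(=O)OC)/C=C(\C)C=C
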